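## Retrosynthetic overview

1. Target ⇒ the 11,20-epoxide is closed last from an 11-hydroxy 20-tosylate; ring B (ten-membered, C1–C10) is opened at C2–C3 (Ni/Cr coupling of a (Z)-dienyl iodide with a C2 aldehyde); ring C (γ-lactone C7, C8, C17, C19, O) is opened at C8–C17 (samarium Reformatsky reaction of a 7-O-(2-bromopropanoyl) 8-ketone).
2. C6–C9 ⇒ a D-glucose-derived xylofuranuronic acid (C7 kept, C8 carried as a protected carbinol, C9 made by decarboxylative radical addition to C10); C5/C16 ⇒ an iodo(formyl) Wittig reagent; C3/C4 ⇒ (Z)-1,2-distannylethene; C17–C19 ⇒ 2-bromopropanoyl bromide.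
3. Ring A (C1, C10, C11, C12, C13, C14) ⇒ cut C11–C12: boat Ireland–Claisen shift of the silyl ketene acetal of a δ-lactone (O14–C20(=O)–C11–C10–C1–C14) that carries an (E)-2-silylvinyl group (C13=C12) on C14; the lactone comes from an iridium-catalysed allylation (C1, C14), lactonisation and the radical coupling (C10).
4. Enabling feature: the spiro-epoxide carbon C11 of ring A is a masked α-hydroxy acid carbon (C20 = carboxyl, epoxide O = α-OH), and C12–C13–C14 is an allyl unit whose C14 oxygen can be lent to C20 as a lactone; the C12 silyl group then returns oxygen to C14, and 11-OH directs the 12,13-diol.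
5. Order of rings: temporary δ-lactone → ring A (step 10) → ring C (step 25) → ring B (step 29) → epoxide (step 31).

Key step: step 10

Remark: briarane numbering (C1–C20) is used for every intermediate; β is the face of ring A that carries Me-15. "Fur" is the C6–C9 sugar unit (3aR,5S,6S,6aR)-6-[(4-methoxybenzyl)oxy]-2,2-dimethyltetrahydrofuro[2,3-d][1,3]dioxol-5-yl, bonded through C9.
Assumption: reagents named without a number, among them (triphenylphosphoranylidene)ketene and (Z)-1,2-bis(tributylstannyl)ethene, are taken as purchased.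

## Route

Step 1
Reactants: 1 (E)-3-(trimethylsilyl)prop-2-en-1-ol; 2 2-methyl-2-vinyloxirane (racemic)
Product: 4 anti diol (2R,3R), via silylpropenal 3 (not isolated)
Conditions: [Ir(cod)Cl]2 (2.5 mol%), Tol-BINAP (5 mol%, antipode giving the 3R carbinol), 4-chloro-3-nitrobenzoic acid (10 mol%), K3PO4 (5 mol%), THF, 60 °C
Reagents that add atoms: none
Why: Krische allylation in its tert-(hydroxy)prenylation form: the catalyst dehydrogenates 1 to enal 3 and opens racemic 2 to one (E)-σ-allyliridium species that adds through a closed chair, so the C14 carbinol and the quaternary C1 are set together as the anti diol (OH anti to CH2OH), with the absolute sense fixed by the ligand.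

Step 2
Reactants: 4 anti diol
Product: 5 β-hydroxy aldehyde
Conditions: TEMPO (10 mol%), PhI(OAc)2 (1.1 equiv), CH2Cl2, rt
Reagents that add atoms: none
Why: Oxoammonium (TEMPO) oxidation should take the primary alcohol, because the secondary allylic hydroxyl sits next to the quaternary carbon; the aldehyde has no α-hydrogen, so C1 cannot epimerise.

Step 3
Reactants: 5 β-hydroxy aldehyde
Product: 7 dihydropyranone, via ester ylide 6 (not isolated)
Conditions: Ph3P=C=C=O (1.2 equiv), toluene, 90 °C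
Reagents that add atoms: (triphenylphosphoranylidene)ketene (O=C=C=P(c1ccccc1)(c1ccccc1)c1ccccc1)
Why: Lactonisation with the Bestmann ylide: the hydroxyl adds to the cumulated ylide and the ester ylide 6 closes by intramolecular Wittig olefination onto the neopentyl aldehyde, giving the ring C10=C11 alkene of the unsaturated δ-lactone without touching C1 or C14.

Step 4
Reactants: 8 1,2:5,6-di-O-isopropylidene-α-D-glucofuranose
Product: 9 3-O-PMB diacetone glucose
Conditions: NaH, 4-methoxybenzyl chloride, Bu4NI (cat.), DMF, 0 °C → rt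
Reagents that add atoms: 4-methoxybenzyl chloride (COc1ccc(CCl)cc1)
Why: Williamson etherification of the only free hydroxyl; no stereocentre is touched.

Step 5
Reactants: 9 3-O-PMB diacetone glucose
Product: 11 xylo-dialdofuranose, via 5,6-diol 10 (not isolated)
Conditions: H5IO6 (1.3 equiv), EtOAc, rt
Reagents that add atoms: none
Why: Periodic acid hydrolyses the terminal acetonide selectively and then cleaves the glycol (Malaprade reaction), leaving the 1,2-acetonide and the configuration at C4 of the sugar (later C9) intact.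

Step 6
Reactants: 11 xylo-dialdofuranose
Product: 12 xylofuranuronic acid
Conditions: NaClO2, NaH2PO4, 2-methyl-2-butene, t-BuOH/H2O, 0 °C → rt
Reagents that add atoms: sodium chlorite ([Na+].[O-]Cl=O)
Why: Pinnick oxidation of the aldehyde under buffered conditions that do not cleave the PMB ether or the acetal.

Step 7
Reactants: 12 xylofuranuronic acid
Product: 13 N-acyloxyphthalimide
Conditions: N-hydroxyphthalimide, N,N'-diisopropylcarbodiimide, DMAP (cat.), CH2Cl2, rt
Reagents that add atoms: N-hydroxyphthalimide (O=C1c2ccccc2C(=O)N1O)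
Why: Carbodiimide esterification gives the redox-active ester needed for reductive radical generation.

Step 8
Reactants: 7 dihydropyranone; 13 N-acyloxyphthalimide
Product: 14 C10-furanosyl δ-lactone
Conditions: Ru(bpy)3(PF6)2 (1 mol%), Hantzsch ester (1.5 equiv), i-Pr2NEt, CH2Cl2, blue LEDs, rt
Reagents that add atoms: none
Why: Redox-active-ester Giese reaction: one-electron reduction of 13 releases CO2 and the furanos-4-yl radical, which should add to C10 of 7 anti to the pseudo-axial C1 vinyl group and trans to the C14 alkenyl group (setting C10) and itself react trans to its neighbouring PMB ether (setting C9), hydrogen transfer from the Hantzsch ester ending the sequence.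

Step 9
Reactants: 14 C10-furanosyl δ-lactone
Product: 15 11-hydroxy δ-lactone
Conditions: KN(SiMe3)2, THF, −78 °C; 2-(phenylsulfonyl)-3-phenyloxaziridine; aq. NH4Cl
Reagents that add atoms: 2-(phenylsulfonyl)-3-phenyloxaziridine (O=S(=O)(c1ccccc1)N1OC1c1ccccc1)
Why: Enolate oxidation with the Davis oxaziridine at the only enolisable carbon, C11; the configuration of the new carbinol does not matter, because C11 becomes planar again in step 10.

Step 10
Reactants: 15 11-hydroxy δ-lactone
Product: 18 ring A hydroxy acid, via cyclic bis-silyl ketene acetal 16 (not isolated), via bis-silylated acid 17 (not isolated)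
Conditions: Me3SiCl, Et3N, KN(SiMe3)2 (2.4 equiv), THF, −78 °C → rt; toluene, 100 °C; K2CO3, MeOH/H2O; pH 4 buffer
Reagents that add atoms: none
Why: Silylation of the hydroxyl and of the lactone enolate gives the cyclic ketene acetal 16, in which O14–C14–C13=C12 and C11=C20–O14 are the six atoms of a [3,3] shift: on heating, C14–O14 breaks while C11–C12 forms and C13=C14 appears. The closest known reactions are the carbocycle-forming Claisen rearrangement of silyl ketene acetals of 6-alkenyl δ-lactones to cyclohex-3-ene carboxylic acids, its α-oxygenated lactone variant, and Ireland–Claisen shifts onto (E)-vinylsilane termini. Ring A (C1, C10, C11, C12, C13, C14) closes by C11–C12 bond formation through an enforced boat (bicyclo[2.2.2]octane-like) transition state, the lactone ring being exchanged for the carbocycle. C11 is set by suprafacial transfer from C14: the new bond forms on the lactone face that carries the alkenyl group, which puts C20 (the carboxyl) β, cis to Me-15 and C9, and the oxygen α, whatever the C11 epimer composition of 15; C12 follows from the E alkene in the boat (SiMe3 β, H α). The step needs O-silylation and enolisation at C11 only, which the single acidic C–H of 15 and in-flask trapping with Me3SiCl should secure, and it needs the C1 vinyl group to stay out, which holds because that group is homoallylic to O14. Mild methanolysis then frees the tertiary hydroxyl and the acid.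

Step 11
Reactants: 18 ring A hydroxy acid
Product: 19 ring A 11,20-diol
Conditions: LiAlH4, THF, 0 °C → 50 °C; Rochelle salt work-up
Reagents that add atoms: none
Why: Hydride reduction of the α-hydroxy acid to the 1,2-diol; the allylsilane, the acetal and the PMB ether are inert to LiAlH4.

Step 12
Reactants: 19 ring A 11,20-diol
Product: 20 20-tosylate
Conditions: 4-methylbenzenesulfonyl chloride, pyridine, 0 °C
Reagents that add atoms: 4-methylbenzenesulfonyl chloride (Cc1ccc(cc1)S(=O)(=O)Cl)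
Why: Sulfonylation of the primary hydroxyl only; the tertiary 11-OH is too hindered, and the hydroxy tosylate stays open without strong base.

Step 13
Reactants: 20 20-tosylate
Product: 22 14α-allylic alcohol, via epoxysilane 21 (not isolated)
Conditions: mCPBA (1.1 equiv), CH2Cl2, 0 °C; then AcOH, rt
Reagents that add atoms: 3-chloroperbenzoic acid (OOC(=O)c1cccc(Cl)c1)
Why: Allylsilane oxidation (epoxidation, then desilylative opening): the peracid should attack C13=C14 anti to the β C–Si bond and syn to the homoallylic 11α-OH, and anti opening of epoxysilane 21 at the β-silyl carbon C13 expels the silyl group, giving the 14α-alcohol and the C12=C13 alkene.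

Step 14
Reactants: 22 14α-allylic alcohol
Product: 23 14-acetate
Conditions: Ac2O, DMAP (cat.), pyridine, CH2Cl2, rt
Reagents that add atoms: acetic anhydride (CC(=O)OC(C)=O)
Why: DMAP-catalysed acetylation of the secondary allylic alcohol; the tertiary 11-OH is not acylated.

Step 15
Reactants: 23 14-acetate
Product: 25 12α,13α-diol, via osmate ester 24 (not isolated)
Conditions: OsO4 (1.05 equiv), TMEDA, CH2Cl2, −78 °C; then aq. NaHSO3, THF, 40 °C
Reagents that add atoms: osmium tetroxide (O=[Os](=O)(=O)=O)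
Why: Hydrogen-bond-directed dihydroxylation: the OsO4·TMEDA complex is held by the allylic tertiary 11α-OH, so both new hydroxyls should enter on the α face (C12, C13), and the hydrogen-bonded ring alkene should react before the neopentyl vinyl group.

Step 16
Reactants: 25 12α,13α-diol
Product: 26 12,13-bis(isovalerate)
Conditions: 3-methylbutanoic anhydride, DMAP, Et3N, CH2Cl2, rt
Reagents that add atoms: 3-methylbutanoic anhydride (CC(C)CC(=O)OC(=O)CC(C)C)
Why: Acylation of the two secondary hydroxyls while the tertiary 11-OH stays free; with steps 14 and 15 this fixes the ester pattern of ring A without any selective acylation.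

Step 17
Reactants: 26 12,13-bis(isovalerate)
Product: 27 C6 lactol
Conditions: AcOH/H2O (4:1), 80 °C
Reagents that add atoms: water (O)
Why: Acid hydrolysis of the 1,2-O-isopropylidene acetal unmasks C6 as a lactol and frees 7-OH; esters, the neopentyl-type tosylate and the PMB ether should tolerate hot aqueous acetic acid.

Step 18
Reactants: 28 (triphenylphosphoranylidene)acetaldehyde
Product: 29 iodo(formyl) ylide
Conditions: N-iodosuccinimide, CH2Cl2, −20 °C → rt
Reagents that add atoms: N-iodosuccinimide (O=C1CCC(=O)N1I)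
Why: Electrophilic iodination of the stabilised ylide; the succinimide anion removes the proton of the α-iodophosphonium salt.

Step 19
Reactants: 27 C6 lactol; 29 iodo(formyl) ylide
Product: 30 seco (Z)-2-iodoenal
Conditions: toluene, 80 °C
Reagents that add atoms: none
Why: Wittig olefination of the lactol through its hydroxy aldehyde form with a stabilised ylide, which places the formyl group (C16) trans to C7 and iodine (the future C4 position) cis to C7; the hindered 9-OH set free on ring opening should not add back to the enal.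

Step 20
Reactants: 30 seco (Z)-2-iodoenal
Product: 31 7-O-(2-bromopropanoate)
Conditions: 2-bromopropanoyl bromide (1.1 equiv), pyridine, CH2Cl2, −78 °C
Reagents that add atoms: 2-bromopropanoyl bromide (CC(Br)C(Br)=O)
Why: Esterification of the allylic 7-OH, while 9-OH is shielded by C10, which lies between two quaternary carbons; the bromine-bearing carbon is a mixture that is erased on enolate formation.

Step 21
Reactants: 31 7-O-(2-bromopropanoate)
Product: 32 16-alcohol
Conditions: NaBH4, CeCl3·7H2O, MeOH, −78 °C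
Reagents that add atoms: none
Why: Luche 1,2-reduction of the enal; the esters, the α-bromo ester and the vinyl iodide survive at low temperature.

Step 22
Reactants: 32 16-alcohol
Product: 33 9,16-diacetate
Conditions: Ac2O, DMAP (cat.), 2,6-lutidine, CH2Cl2, 0 °C → rt
Reagents that add atoms: acetic anhydride (CC(=O)OC(C)=O)
Why: Acetylation of the primary allylic 16-OH and the hindered secondary 9-OH; both tertiary hydroxyls stay free.

Step 23
Reactants: 33 9,16-diacetate
Product: 34 8-alcohol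
Conditions: DDQ, CH2Cl2/pH 7 buffer, 0 °C
Reagents that add atoms: none
Why: Oxidative cleavage of the PMB ether under neutral conditions that leave esters, the vinyl iodide and the tosylate alone.

Step 24
Reactants: 34 8-alcohol
Product: 35 8-ketone
Conditions: Dess–Martin periodinane, NaHCO3, CH2Cl2, rt
Reagents that add atoms: none
Why: Dess–Martin oxidation under buffered conditions that should not epimerise the α-acyloxy centres C7 and C9.

Step 25
Reactants: 35 8-ketone
Product: 36 ring C lactone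
Conditions: SmI2 (2.2 equiv), THF, −78 °C
Reagents that add atoms: none
Why: Samarium-mediated intramolecular Reformatsky reaction (5-exo-trig): divalent samarium reduces the α-bromo ester first, and the samarium enolate adds to the neighbouring C8 ketone through a chelated transition state that should place the bulky C9 branch trans to the C6 alkenyl group and the methyl trans to C9, giving 8α-OH with Me-18 cis to it.

Step 26
Reactants: 36 ring C lactone
Product: 38 C2 aldehyde, via vicinal diol 37 (not isolated)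
Conditions: OsO4 (2 mol%), NaIO4 (4 equiv), 2,6-lutidine, dioxane/H2O (3:1), rt
Reagents that add atoms: sodium periodate ([Na+].[O-]I(=O)(=O)=O)
Why: Lemieux–Johnson cleavage of the C1 vinyl group, the only alkene that is not deactivated (the other carries iodine and two allylic ester oxygens); the aldehyde has no α-hydrogen.

Step 27
Reactants: 38 C2 aldehyde
Product: 39 (Z)-dienylstannane
Conditions: (Z)-1,2-bis(tributylstannyl)ethene (3 equiv), Pd2(dba)3 (5 mol%), AsPh3 (20 mol%), NMP, rt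
Reagents that add atoms: (Z)-1,2-bis(tributylstannyl)ethene (CCCC[Sn](CCCC)(CCCC)/C=C\[Sn](CCCC)(CCCC)CCCC)
Why: Stille coupling at the C5–I bond with retention at both alkenes; excess distannane should ensure single coupling, and weakly ligated zerovalent palladium at room temperature should not ionise the allylic esters.

Step 28
Reactants: 39 (Z)-dienylstannane
Product: 40 (Z)-dienyl iodide
Conditions: I2 (1.05 equiv), CH2Cl2, 0 °C
Reagents that add atoms: iodine (II)
Why: Iododestannylation with retention of the Z geometry.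

Step 29
Reactants: 40 (Z)-dienyl iodide
Product: 41 ten-membered 2-carbinol
Conditions: CrCl2 (10 equiv), NiCl2 (1 mol%), DMSO/THF, rt, 2 mM
Reagents that add atoms: none
Why: Nozaki–Hiyama–Kishi macrocyclisation: nickel-catalysed insertion into the C3–I bond, transfer to trivalent chromium and addition of the alkenylchromium to the neopentyl C2 aldehyde at high dilution should close ring B with the Z alkene kept; the 2-OH configuration is expected from addition to the aldehyde rotamer that holds the carbonyl anti to C14, on the outer face of the forming ring.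

Step 30
Reactants: 41 ten-membered 2-carbinol
Product: 42 2-acetate
Conditions: Ac2O, DMAP (cat.), pyridine, CH2Cl2, rt
Reagents that add atoms: acetic anhydride (CC(=O)OC(C)=O)
Why: Acetylation of the secondary allylic 2-OH; the tertiary 8-OH and 11-OH are not acylated.

Step 31
Reactants: 42 2-acetate
Product: 43 CNP0303383.2
Conditions: DBU (3 equiv), MeCN, 0 °C → rt
Reagents that add atoms: none
Why: Intramolecular Williamson reaction (3-exo-tet): the tertiary 11α-oxygen displaces the C20 tosylate and forms the spiro-epoxide with retention at C11; ring closure should outrun acyl migration from O12, and the base would also bring any C17 epimer to the more stable arrangement with Me-18 cis to 8-OH.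

## Compound list

1 | (E)-3-(trimethylsilyl)prop-2-en-1-ol | C[Si](C)(C)/C=C/CO | starting material
2 | 2-methyl-2-vinyloxirane (isoprene monoxide, racemic) | CC1(C=C)CO1 | starting material
3 | (E)-3-(trimethylsilyl)prop-2-enal | C[Si](C)(C)/C=C/C=O | intermediate
4 | (2R,3R,4E)-2-ethenyl-2-methyl-5-(trimethylsilyl)pent-4-ene-1,3-diol | C[Si](C)(C)/C=C/[C@@H](O)[C@](C)(C=C)CO | intermediate
5 | (2S,3R,4E)-2-ethenyl-3-hydroxy-2-methyl-5-(trimethylsilyl)pent-4-enal | C[Si](C)(C)/C=C/[C@@H](O)[C@](C)(C=C)C=O | intermediate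
6 | 3-O-[(triphenylphosphoranylidene)acetyl] derivative of 5 (ester ylide) | C[Si](C)(C)/C=C/[C@@H](OC(=O)C=P(c1ccccc1)(c1ccccc1)c1ccccc1)[C@](C)(C=C)C=O | intermediate
7 | (5R,6R)-5-ethenyl-5-methyl-6-[(E)-2-(trimethylsilyl)ethenyl]-5,6-dihydro-2H-pyran-2-one | C[Si](C)(C)/C=C/[C@H]1OC(=O)C=C[C@@]1(C)C=C | intermediate
8 | 1,2:5,6-di-O-isopropylidene-α-D-glucofuranose | CC1(C)OC[C@@H](O1)[C@H]1O[C@@H]2OC(C)(C)O[C@@H]2[C@H]1O | starting material
9 | 1,2:5,6-di-O-isopropylidene-3-O-(4-methoxybenzyl)-α-D-glucofuranose | CC1(C)OC[C@@H](O1)[C@H]1O[C@@H]2OC(C)(C)O[C@@H]2[C@H]1OCc1ccc(OC)cc1 | intermediate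
10 | 1,2-O-isopropylidene-3-O-(4-methoxybenzyl)-α-D-glucofuranose | OC[C@@H](O)[C@H]1O[C@@H]2OC(C)(C)O[C@@H]2[C@H]1OCc1ccc(OC)cc1 | intermediate
11 | 1,2-O-isopropylidene-3-O-(4-methoxybenzyl)-α-D-xylo-pentodialdo-1,4-furanose | O=C[C@H]1O[C@@H]2OC(C)(C)O[C@@H]2[C@H]1OCc1ccc(OC)cc1 | intermediate
12 | 1,2-O-isopropylidene-3-O-(4-methoxybenzyl)-α-D-xylofuranuronic acid | OC(=O)[C@H]1O[C@@H]2OC(C)(C)O[C@@H]2[C@H]1OCc1ccc(OC)cc1 | intermediate
13 | 1,3-dioxoisoindolin-2-yl 1,2-O-isopropylidene-3-O-(4-methoxybenzyl)-α-D-xylofuranuronate | O=C(ON1C(=O)c2ccccc2C1=O)[C@H]1O[C@@H]2OC(C)(C)O[C@@H]2[C@H]1OCc1ccc(OC)cc1 | intermediate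
14 | (4S,5R,6R)-5-ethenyl-4-Fur-5-methyl-6-[(E)-2-(trimethylsilyl)ethenyl]tetrahydro-2H-pyran-2-one (Fur on C10, cis to Me-15, trans to the C14 alkenyl group) | C[Si](C)(C)/C=C/[C@H]1OC(=O)C[C@H]([C@@H]2O[C@@H]3OC(C)(C)O[C@@H]3[C@H]2OCc2ccc(OC)cc2)[C@@]1(C)C=C | intermediate
15 | 3-hydroxy derivative of 14 (11-hydroxy δ-lactone, both C11 epimers) | C[Si](C)(C)/C=C/[C@H]1OC(=O)C(O)[C@H]([C@@H]2O[C@@H]3OC(C)(C)O[C@@H]3[C@H]2OCc2ccc(OC)cc2)[C@@]1(C)C=C | intermediate
16 | cyclic ketene acetal of 15 with Me3SiO on C20 and on C11 | C[Si](C)(C)/C=C/[C@H]1OC(O[Si](C)(C)C)=C(O[Si](C)(C)C)[C@H]([C@@H]2O[C@@H]3OC(C)(C)O[C@@H]3[C@H]2OCc2ccc(OC)cc2)[C@@]1(C)C=C | intermediate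
17 | trimethylsilyl ester and 11-O-trimethylsilyl ether of 18 | C[Si](C)(C)OC(=O)[C@@]1(O[Si](C)(C)C)[C@@H]([Si](C)(C)C)C=C[C@](C)(C=C)[C@H]1[C@@H]1O[C@@H]2OC(C)(C)O[C@@H]2[C@H]1OCc1ccc(OC)cc1 | intermediate
18 | ring A acid: 11α-hydroxy-1β-methyl-12β-(trimethylsilyl)-1α-vinyl-10β-Fur-cyclohex-13-ene-11β-carboxylic acid (briarane locants) | OC(=O)[C@@]1(O)[C@@H]([Si](C)(C)C)C=C[C@](C)(C=C)[C@H]1[C@@H]1O[C@@H]2OC(C)(C)O[C@@H]2[C@H]1OCc1ccc(OC)cc1 | intermediate
19 | ring A diol: 18 with the carboxyl reduced to C20H2OH (11α-OH) | OC[C@@]1(O)[C@@H]([Si](C)(C)C)C=C[C@](C)(C=C)[C@H]1[C@@H]1O[C@@H]2OC(C)(C)O[C@@H]2[C@H]1OCc1ccc(OC)cc1 | intermediate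
20 | 20-O-(4-methylbenzenesulfonyl) derivative of 19 | Cc1ccc(cc1)S(=O)(=O)OC[C@@]1(O)[C@@H]([Si](C)(C)C)C=C[C@](C)(C=C)[C@H]1[C@@H]1O[C@@H]2OC(C)(C)O[C@@H]2[C@H]1OCc1ccc(OC)cc1 | intermediate
21 | 13α,14α-epoxide of 20 (12β-SiMe3 kept) | Cc1ccc(cc1)S(=O)(=O)OC[C@@]1(O)[C@@H]([Si](C)(C)C)[C@@H]2O[C@@H]2[C@](C)(C=C)[C@H]1[C@@H]1O[C@@H]2OC(C)(C)O[C@@H]2[C@H]1OCc1ccc(OC)cc1 | intermediate
22 | ring A allylic alcohol: 14α-OH, C12=C13, 11α-OH, 20-OTs, 1α-vinyl, 10β-Fur | Cc1ccc(cc1)S(=O)(=O)OC[C@@]1(O)C=C[C@H](O)[C@](C)(C=C)[C@H]1[C@@H]1O[C@@H]2OC(C)(C)O[C@@H]2[C@H]1OCc1ccc(OC)cc1 | intermediate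
23 | 14-O-acetate of 22 | Cc1ccc(cc1)S(=O)(=O)OC[C@@]1(O)C=C[C@H](OC(C)=O)[C@](C)(C=C)[C@H]1[C@@H]1O[C@@H]2OC(C)(C)O[C@@H]2[C@H]1OCc1ccc(OC)cc1 | intermediate
24 | 12α,13α-O-osmate ester of 25 (dioxo, TMEDA chelate, hexavalent osmium) | Cc1ccc(cc1)S(=O)(=O)OC[C@@]1(O)[C@@H]2O[Os-2]3(=O)(=O)([N+](C)(C)CC[N+]3(C)C)O[C@@H]2[C@H](OC(C)=O)[C@](C)(C=C)[C@H]1[C@@H]1O[C@@H]2OC(C)(C)O[C@@H]2[C@H]1OCc1ccc(OC)cc1 | intermediate
25 | 12α,13α-diol from 23 | Cc1ccc(cc1)S(=O)(=O)OC[C@@]1(O)[C@H](O)[C@H](O)[C@H](OC(C)=O)[C@](C)(C=C)[C@H]1[C@@H]1O[C@@H]2OC(C)(C)O[C@@H]2[C@H]1OCc1ccc(OC)cc1 | intermediate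
26 | 12,13-bis(3-methylbutanoate) of 25 | Cc1ccc(cc1)S(=O)(=O)OC[C@@]1(O)[C@H](OC(=O)CC(C)C)[C@H](OC(=O)CC(C)C)[C@H](OC(C)=O)[C@](C)(C=C)[C@H]1[C@@H]1O[C@@H]2OC(C)(C)O[C@@H]2[C@H]1OCc1ccc(OC)cc1 | intermediate
27 | lactol: 26 without the isopropylidene group (C6 hemiacetal, 7-OH free, 8-OPMB; both anomers) | Cc1ccc(cc1)S(=O)(=O)OC[C@@]1(O)[C@H](OC(=O)CC(C)C)[C@H](OC(=O)CC(C)C)[C@H](OC(C)=O)[C@](C)(C=C)[C@H]1[C@@H]1OC(O)[C@H](O)[C@H]1OCc1ccc(OC)cc1 | intermediate
28 | (triphenylphosphoranylidene)acetaldehyde | O=CC=P(c1ccccc1)(c1ccccc1)c1ccccc1 | starting material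
29 | 2-iodo-2-(triphenylphosphoranylidene)acetaldehyde | O=CC(I)=P(c1ccccc1)(c1ccccc1)c1ccccc1 | intermediate
30 | seco enal: ring A of 26 with the chain C9H(OH)–C8H(OPMB)–C7H(OH)–C6H=C5(I)–C16HO on C10, iodine cis to C7 | Cc1ccc(cc1)S(=O)(=O)OC[C@@]1(O)[C@H](OC(=O)CC(C)C)[C@H](OC(=O)CC(C)C)[C@H](OC(C)=O)[C@](C)(C=C)[C@H]1[C@H](O)[C@H](OCc1ccc(OC)cc1)[C@@H](O)/C=C(I)/C=O | intermediate
31 | 7-O-(2-bromopropanoyl) ester of 30 (both bromo epimers) | Cc1ccc(cc1)S(=O)(=O)OC[C@@]1(O)[C@H](OC(=O)CC(C)C)[C@H](OC(=O)CC(C)C)[C@H](OC(C)=O)[C@](C)(C=C)[C@H]1[C@H](O)[C@H](OCc1ccc(OC)cc1)[C@@H](OC(=O)C(C)Br)/C=C(I)/C=O | intermediate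
32 | 16-alcohol from 31 | Cc1ccc(cc1)S(=O)(=O)OC[C@@]1(O)[C@H](OC(=O)CC(C)C)[C@H](OC(=O)CC(C)C)[C@H](OC(C)=O)[C@](C)(C=C)[C@H]1[C@H](O)[C@H](OCc1ccc(OC)cc1)[C@@H](OC(=O)C(C)Br)/C=C(I)/CO | intermediate
33 | 9,16-di-O-acetate of 32 | Cc1ccc(cc1)S(=O)(=O)OC[C@@]1(O)[C@H](OC(=O)CC(C)C)[C@H](OC(=O)CC(C)C)[C@H](OC(C)=O)[C@](C)(C=C)[C@H]1[C@H](OC(C)=O)[C@H](OCc1ccc(OC)cc1)[C@@H](OC(=O)C(C)Br)/C=C(I)/COC(C)=O | intermediate
34 | 8-alcohol from 33 (PMB removed) | Cc1ccc(cc1)S(=O)(=O)OC[C@@]1(O)[C@H](OC(=O)CC(C)C)[C@H](OC(=O)CC(C)C)[C@H](OC(C)=O)[C@](C)(C=C)[C@H]1[C@H](OC(C)=O)[C@H](O)[C@@H](OC(=O)C(C)Br)/C=C(I)/COC(C)=O | intermediate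
35 | 8-ketone from 34 | Cc1ccc(cc1)S(=O)(=O)OC[C@@]1(O)[C@H](OC(=O)CC(C)C)[C@H](OC(=O)CC(C)C)[C@H](OC(C)=O)[C@](C)(C=C)[C@H]1[C@H](OC(C)=O)C(=O)[C@@H](OC(=O)C(C)Br)/C=C(I)/COC(C)=O | intermediate
36 | ring C lactone: 8α-hydroxy-17-methyl γ-lactone (C19–O7) with a (Z)-3-acetoxy-2-iodoprop-1-enyl group on C7; ring A as in 26 | Cc1ccc(cc1)S(=O)(=O)OC[C@@]1(O)[C@H](OC(=O)CC(C)C)[C@H](OC(=O)CC(C)C)[C@H](OC(C)=O)[C@](C)(C=C)[C@H]1[C@H](OC(C)=O)[C@]2(O)[C@@H](C)C(=O)O[C@H]2/C=C(I)/COC(C)=O | intermediate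
37 | vicinal diol from the C1 vinyl group of 36 | Cc1ccc(cc1)S(=O)(=O)OC[C@@]1(O)[C@H](OC(=O)CC(C)C)[C@H](OC(=O)CC(C)C)[C@H](OC(C)=O)[C@](C)(C(O)CO)[C@H]1[C@H](OC(C)=O)[C@]2(O)[C@@H](C)C(=O)O[C@H]2/C=C(I)/COC(C)=O | intermediate
38 | C2 aldehyde (1α-formyl) from 36 | Cc1ccc(cc1)S(=O)(=O)OC[C@@]1(O)[C@H](OC(=O)CC(C)C)[C@H](OC(=O)CC(C)C)[C@H](OC(C)=O)[C@](C)(C=O)[C@H]1[C@H](OC(C)=O)[C@]2(O)[C@@H](C)C(=O)O[C@H]2/C=C(I)/COC(C)=O | intermediate
39 | dienylstannane: 38 with (Z)-2-(tributylstannyl)ethenyl on C5 in place of iodine | Cc1ccc(cc1)S(=O)(=O)OC[C@@]1(O)[C@H](OC(=O)CC(C)C)[C@H](OC(=O)CC(C)C)[C@H](OC(C)=O)[C@](C)(C=O)[C@H]1[C@H](OC(C)=O)[C@]2(O)[C@@H](C)C(=O)O[C@H]2/C=C(\C=C/[Sn](CCCC)(CCCC)CCCC)COC(C)=O | intermediate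
40 | dienyl iodide: 39 with iodine in place of tin (3Z) | Cc1ccc(cc1)S(=O)(=O)OC[C@@]1(O)[C@H](OC(=O)CC(C)C)[C@H](OC(=O)CC(C)C)[C@H](OC(C)=O)[C@](C)(C=O)[C@H]1[C@H](OC(C)=O)[C@]2(O)[C@@H](C)C(=O)O[C@H]2/C=C(\C=C/I)COC(C)=O | intermediate
41 | ten-membered carbinol: 2-deacetyl target with 11-OH and 20-OTs in place of the epoxide | CC(=O)OCC1=C/[C@@H]2OC(=O)[C@H](C)[C@@]2(O)[C@@H](OC(C)=O)[C@H]2[C@@](O)(COS(=O)(=O)c3ccc(C)cc3)[C@H](OC(=O)CC(C)C)[C@H](OC(=O)CC(C)C)[C@H](OC(C)=O)[C@]2(C)[C@@H](O)/C=C\1 | intermediate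
42 | 2-O-acetate of 41 | CC(=O)OCC1=C/[C@@H]2OC(=O)[C@H](C)[C@@]2(O)[C@@H](OC(C)=O)[C@H]2[C@@](O)(COS(=O)(=O)c3ccc(C)cc3)[C@H](OC(=O)CC(C)C)[C@H](OC(=O)CC(C)C)[C@H](OC(C)=O)[C@]2(C)[C@@H](OC(C)=O)/C=C\1 | intermediate
43 | CNP0303383.2 | CC(=O)OCC1=C/[C@@H]2OC(=O)[C@H](C)[C@@]2(O)[C@@H](OC(C)=O)[C@H]2[C@@]3(CO3)[C@H](OC(=O)CC(C)C)[C@H](OC(=O)CC(C)C)[C@H](OC(C)=O)[C@]2(C)[C@@H](OC(C)=O)/C=C\1 | target

## Summary

Total step count: 31. Longest linear sequence: 27 steps (8 → 43 through steps 4–17 and 19–31).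

Steps most likely to fail:

Step 10. The fully substituted, α-silyloxy ketene acetal must eclipse the C10 sugar branch in the enforced boat, so the rearrangement may be slow and give way to thermal decomposition or desilylation before C11–C12 forms. Fallback: setting out from 14 (no oxygen on C11), the simpler mono-silyl ketene acetal (LiN(i-Pr)2, Me3SiCl, THF, −78 °C; toluene, 100 °C) rearranges through the same boat to the 11-deoxy ring A acid F3. Esterification with Me3SiCHN2 gives its methyl ester F4. The ester enolate (KN(SiMe3)2, THF, −78 °C) is hydroxylated with the Davis oxaziridine on the α face, anti to the 12β-silyl group, giving the 11α-hydroxy methyl ester F5, and LiAlH4 reduction comes back to the route at 19.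

Step 8. The β-carbon of 7 lies next to the quaternary C1, so the secondary radical may add too slowly; hydrogen transfer to the radical before addition, or 5-exo closure of the adduct radical onto the vinylsilane, would then take over, and the facial preference at the sugar radical may be weak. Fallback: setting out from 5, Knoevenagel condensation with dimethyl malonate (piperidinium acetate, benzene, reflux) with lactonisation in the flask gives the doubly activated methyl (5R,6R)-5-ethenyl-5-methyl-2-oxo-6-[(E)-2-(trimethylsilyl)ethenyl]-5,6-dihydro-2H-pyran-3-carboxylate F1. The radical from 13, under the conditions of step 8, adds to this alkylidene malonate-type acceptor to give the 11-methoxycarbonyl adduct F2, and Krapcho demethoxycarbonylation (LiCl, wet DMSO, 120 °C) comes back to the route at 14.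

Step 29. Ring strain in the ten-membered diene may favour intermolecular coupling over ring closure, and facial selectivity at the C2 aldehyde may be poor. Fallback: setting out from 38, Stille coupling with tributyl(vinyl)stannane (Pd2(dba)3, AsPh3) gives the diene aldehyde F6. Ni/Cr-mediated addition of vinyl iodide (CrCl2, NiCl2, chiral sulfonamide ligand, so that the reagent controls C2) gives the divinyl carbinol F7, and acetylation gives the triene acetate F8. Ring-closing metathesis with the second-generation Hoveyda–Grubbs catalyst (dilute toluene, 80 °C) then forms C3=C4, cis in the ring, and comes back to the route at 42.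

## Further compounds

F1 | step 8 | methyl (5R,6R)-5-ethenyl-5-methyl-2-oxo-6-[(E)-2-(trimethylsilyl)ethenyl]-5,6-dihydro-2H-pyran-3-carboxylate | C[Si](C)(C)/C=C/[C@H]1OC(=O)C(C(=O)OC)=C[C@@]1(C)C=C
F2 | step 8 | 3-(methoxycarbonyl) derivative of 14 | C[Si](C)(C)/C=C/[C@H]1OC(=O)C(C(=O)OC)[C@H]([C@@H]2O[C@@H]3OC(C)(C)O[C@@H]3[C@H]2OCc2ccc(OC)cc2)[C@@]1(C)C=C
F3 | step 10 | 11-deoxy analogue of 18 (11α-H, 11β-CO2H) | OC(=O)[C@H]1[C@@H]([Si](C)(C)C)C=C[C@](C)(C=C)[C@H]1[C@@H]1O[C@@H]2OC(C)(C)O[C@@H]2[C@H]1OCc1ccc(OC)cc1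
F4 | step 10 | methyl ester of F3 | COC(=O)[C@H]1[C@@H]([Si](C)(C)C)C=C[C@](C)(C=C)[C@H]1[C@@H]1O[C@@H]2OC(C)(C)O[C@@H]2[C@H]1OCc1ccc(OC)cc1
F5 | step 10 | methyl ester of 18 | COC(=O)[C@@]1(O)[C@@H]([Si](C)(C)C)C=C[C@](C)(C=C)[C@H]1[C@@H]1O[C@@H]2OC(C)(C)O[C@@H]2[C@H]1OCc1ccc(OC)cc1
F6 | step 29 | 38 with ethenyl on C5 in place of iodine | Cc1ccc(cc1)S(=O)(=O)OC[C@@]1(O)[C@H](OC(=O)CC(C)C)[C@H](OC(=O)CC(C)C)[C@H](OC(C)=O)[C@](C)(C=O)[C@H]1[C@H](OC(C)=O)[C@]2(O)[C@@H](C)C(=O)O[C@H]2/C=C(\C=C)COC(C)=O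
F7 | step 29 | 2-hydroxy-2-vinyl adduct of F6 | Cc1ccc(cc1)S(=O)(=O)OC[C@@]1(O)[C@H](OC(=O)CC(C)C)[C@H](OC(=O)CC(C)C)[C@H](OC(C)=O)[C@](C)([C@@H](O)C=C)[C@H]1[C@H](OC(C)=O)[C@]2(O)[C@@H](C)C(=O)O[C@H]2/C=C(\C=C)COC(C)=O
F8 | step 29 | 2-O-acetate of F7 | Cc1ccc(cc1)S(=O)(=O)OC[C@@]1(O)[C@H](OC(=O)CC(C)C)[C@H](OC(=O)CC(C)C)[C@H](OC(C)=O)[C@](C)([C@@H](OC(C)=O)C=C)[C@H]1[C@H](OC(C)=O)[C@]2(O)[C@@H](C)C(=O)O[C@H]2/C=C(\C=C)COC(C)=O
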